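**Retrosynthetic overview**

1. 22 ⇐ 21 ⇐ 20 ⇐ 19 ⇐ 18: the end game changes only oxygen substituents (MOM hydrolysis, O-acylation, O-desilylation, oxidative demethylation of the ring B 1-hydroxy-4-methoxy pair to the quinone).
2. 18 ⇐ 6 + 16: ring B (C1, C2, C3, C4, C4a, C8a) carries oxygen at C1 and C4, its only carbon substituent at C2 next to C1, and hydrogen at C3. An aryl(methoxy)carbene chromium complex, a terminal alkyne and one CO ligand give exactly this pattern, forming C3–C4, C1–C2 and C1–C8a.
3. 6 ⇐ 1 + 3 (MOM protection, Br/Li exchange, acylchromate, O-methylation); 16 ⇐ 7 + 10 (Weinreb ynone, asymmetric transfer hydrogenation setting the only stereocentre as S, O-silylation, C-desilylation).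
4. Ring order: ring A is present from 1; ring B is the only ring made, in step 8.

Key step: step 8

Remark: the sense of induction in step 5 is assigned by analogy with aryl ketones (alkynyl in the place of aryl); complex 17, whose η6 bonding a SMILES string cannot show, is written as the arene and the Cr(CO)3 unit joined by a dot.

**Route**

Step 1
Reactants: 1 bromohydroquinone
Product: 2 2-bromo-1,4-bis(methoxymethoxy)benzene
Conditions: MOMCl, i-Pr2NEt, CH2Cl2, 0 °C to rt
Reagents that add atoms: chloromethyl methyl ether, COCCl
Why: Double O-alkylation of the two phenols (Williamson-type ether formation) under amine base should give the bis-MOM ether, a group that tolerates the aryllithium, the benzannulation and the cerium oxidation and is removed last under mild acid.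

Step 2
Reactants: 2 2-bromo-1,4-bis(methoxymethoxy)benzene; 3 chromium hexacarbonyl Cr(CO)6
Product: 6 pentacarbonyl[methoxy(2,5-bis(methoxymethoxy)phenyl)carbene]chromium, via aryllithium 4 (not isolated), via lithium acylchromate 5 (not isolated)
Conditions: t-BuLi (2 equiv), Et2O, −78 °C; Cr(CO)6, −78 °C to rt; then Me3OBF4, CH2Cl2, 0 °C
Reagents that add atoms: trimethyloxonium tetrafluoroborate, C[O+](C)C.F[B-](F)(F)F
Why: Fischer carbene synthesis, in which bromine–lithium exchange, addition of the aryllithium to a carbonyl ligand and O-methylation of the acylchromate with a Meerwein salt follow one another, a sequence established for ortho-alkoxyaryl lithium reagents.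

Step 3
Reactants: 7 4-methylpent-3-enoic acid
Product: 9 N-methoxy-N,4-dimethylpent-3-enamide, via acylimidazole 8 (not isolated)
Conditions: 1,1'-carbonyldiimidazole, CH2Cl2, 0 °C to rt; then MeNH(OMe)·HCl, rt
Reagents that add atoms: N,O-dimethylhydroxylamine hydrochloride, CNOC.Cl
Why: Amide formation through the acylimidazole is neutral, so the β,γ-double bond should stay out of conjugation, and the Weinreb amide is the acyl donor needed for step 4.

Step 4
Reactants: 9 N-methoxy-N,4-dimethylpent-3-enamide; 10 trimethylsilylacetylene
Product: 13 6-methyl-1-(trimethylsilyl)hept-5-en-1-yn-3-one, via lithium (trimethylsilyl)acetylide 11 (not isolated), via tetrahedral lithium alkoxide 12 (not isolated)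
Conditions: 10, n-BuLi, THF, −78 °C; then 9, −78 to 0 °C; AcOH, −78 °C
Reagents that add atoms: none
Why: Weinreb ketone synthesis, in which the acetylide adds once and the chelated alkoxide 12 survives until the cold acidic quench, which keeps the released amine protonated so that it cannot add to the ynone and limits migration of the alkene into conjugation.

Step 5
Reactants: 13 6-methyl-1-(trimethylsilyl)hept-5-en-1-yn-3-one
Product: 14 (S)-6-methyl-1-(trimethylsilyl)hept-5-en-1-yn-3-ol
Conditions: Ru[(S,S)-TsNCHPhCHPhNH](p-cymene) (1 mol %), i-PrOH, rt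
Reagents that add atoms: none
Why: Noyori asymmetric transfer hydrogenation of an alkynyl ketone under base-free conditions, in which hydride and proton pass from the ruthenium hydride–amine through a six-membered transition state with the alkynyl group in the place usually held by an aryl group, so that the (S,S) ligand should deliver hydride to the face that gives the (S) carbinol, the only stereocentre of the target.

Step 6
Reactants: 14 (S)-6-methyl-1-(trimethylsilyl)hept-5-en-1-yn-3-ol
Product: 15 (S)-3-(tert-butyldimethylsilyloxy)-6-methyl-1-(trimethylsilyl)hept-5-en-1-yne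
Conditions: TBSCl, imidazole, DMF, rt
Reagents that add atoms: tert-butyldimethylsilyl chloride, CC(C)(C)[Si](C)(C)Cl
Why: Imidazole-promoted O-silylation of the secondary alcohol should give a robust ether that keeps the propargylic oxygen from interfering in the benzannulation.

Step 7
Reactants: 15 (S)-3-(tert-butyldimethylsilyloxy)-6-methyl-1-(trimethylsilyl)hept-5-en-1-yne
Product: 16 (S)-3-(tert-butyldimethylsilyloxy)-6-methylhept-5-en-1-yne
Conditions: K2CO3 (cat.), MeOH, rt
Reagents that add atoms: none
Why: Methoxide-mediated protodesilylation should cleave only the C(sp)–Si bond, the hindered secondary O-silyl ether being stable to K2CO3 in methanol, and frees the terminal alkyne that controls regiochemistry in step 8.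

Step 8
Reactants: 6 pentacarbonyl[methoxy(2,5-bis(methoxymethoxy)phenyl)carbene]chromium; 16 (S)-3-(tert-butyldimethylsilyloxy)-6-methylhept-5-en-1-yne
Product: 18 (S)-2-[1-(tert-butyldimethylsilyloxy)-4-methylpent-3-enyl]-4-methoxy-5,8-bis(methoxymethoxy)naphthalen-1-ol, via tricarbonylchromium naphthol complex 17 (not isolated)
Conditions: THF, 55 °C, argon; then air, Et2O, rt; product taken on without delay
Reagents that add atoms: none
Why: Dötz benzannulation: loss of one CO from the zerovalent chromium complex 6 lets the terminal alkyne coordinate and insert into the chromium–carbene bond, and CO insertion then gives a chromium-bound aryl vinylketene; the closest precedent is the benzannulation of aryl(methoxy)carbene pentacarbonylchromium complexes with terminal alkynes, propargylic silyl ethers included. Ring B closes by six-electron electrocyclisation of this dienylketene onto C6 of the aryl group, the only free ortho carbon, which completes the bonds C3–C4, C1–C2 and C1–C8a; tautomerisation gives the naphthol as its Cr(CO)3 complex 17, from which air releases 18. No stereocentre is formed, and the propargylic centre of 16 lies outside the reacting array and should pass through unchanged. The step needs regioselective insertion, which the terminal alkyne secures: its unsubstituted carbon bonds to the carbene carbon, so the bulky silyloxy-bearing carbon ends up next to the CO-derived C1 and the side chain sits at C2. Silyl protection keeps the propargylic oxygen from intercepting the ketene, the trisubstituted alkene is inert to the carbene at this temperature, and THF favours phenol formation over cyclisation without CO insertion.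

Step 9
Reactants: 18 (S)-2-[1-(tert-butyldimethylsilyloxy)-4-methylpent-3-enyl]-4-methoxy-5,8-bis(methoxymethoxy)naphthalen-1-ol
Product: 19 (S)-2-[1-(tert-butyldimethylsilyloxy)-4-methylpent-3-enyl]-5,8-bis(methoxymethoxy)naphthalene-1,4-dione
Conditions: (NH4)2Ce(NO3)6 (2.2 equiv), MeCN/H2O, 0 °C, short reaction time
Reagents that add atoms: water, O
Why: Oxidative demethylation of a 4-methoxy-1-naphthol by tetravalent cerium, in which ring B with its free phenol is oxidised far more easily than MOM-capped ring A, water adds at C4 and methanol leaves, so the quinone should form on ring B only while a short time at 0 °C spares the MOM and silyl ethers and the alkene.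

Step 10
Reactants: 19 (S)-2-[1-(tert-butyldimethylsilyloxy)-4-methylpent-3-enyl]-5,8-bis(methoxymethoxy)naphthalene-1,4-dione
Product: 20 (S)-2-(1-hydroxy-4-methylpent-3-enyl)-5,8-bis(methoxymethoxy)naphthalene-1,4-dione
Conditions: HF·pyridine, pyridine, THF, 0 °C to rt
Reagents that add atoms: none
Why: Fluoride-mediated Si–O cleavage with buffered HF·pyridine avoids basic fluoride, which would attack the quinone, and should leave the aryl MOM acetals, the alkene and the stereocentre (no C–O bond is broken) untouched.

Step 11
Reactants: 20 (S)-2-(1-hydroxy-4-methylpent-3-enyl)-5,8-bis(methoxymethoxy)naphthalene-1,4-dione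
Product: 21 (S)-1-[5,8-bis(methoxymethoxy)-1,4-dioxo-1,4-dihydronaphthalen-2-yl]-4-methylpent-3-enyl 3-methylbutanoate
Conditions: 3-methylbutanoic acid, DCC, DMAP (cat.), CH2Cl2, 0 °C to rt
Reagents that add atoms: 3-methylbutanoic acid, CC(C)CC(=O)O
Why: Steglich esterification (carbodiimide activation, DMAP acyl transfer) should acylate the only free hydroxyl under neutral conditions with retention, since the C–O bond of the stereocentre is not broken.

Step 12
Reactants: 21 (S)-1-[5,8-bis(methoxymethoxy)-1,4-dioxo-1,4-dihydronaphthalen-2-yl]-4-methylpent-3-enyl 3-methylbutanoate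
Product: 22 isovalerylalkannin, (S)-1-(5,8-dihydroxy-1,4-dioxo-1,4-dihydronaphthalen-2-yl)-4-methylpent-3-enyl 3-methylbutanoate
Conditions: 2 M aq. HCl, i-PrOH/THF, rt, stopped at full conversion
Reagents that add atoms: none
Why: Acid-catalysed acetal hydrolysis, in which the two MOM ethers peri to the quinone carbonyls are cleaved by dilute acid (the freed phenols are stabilised by hydrogen bonds to the carbonyls) while the hindered secondary ester and the trisubstituted alkene should survive dilute HCl in a poorly nucleophilic solvent at room temperature.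

**Compound list**

1 | bromohydroquinone (2-bromobenzene-1,4-diol) | Oc1ccc(O)c(Br)c1 | starting material
2 | 2-bromo-1,4-bis(methoxymethoxy)benzene | COCOc1ccc(OCOC)c(Br)c1 | intermediate
3 | chromium hexacarbonyl Cr(CO)6 | O=C=[Cr](=C=O)(=C=O)(=C=O)(=C=O)=C=O | starting material
4 | [2,5-bis(methoxymethoxy)phenyl]lithium | [Li]c1cc(OCOC)ccc1OCOC | intermediate
5 | lithium pentacarbonyl[2,5-bis(methoxymethoxy)benzoyl]chromate | [Li+].[O-]C(c1cc(OCOC)ccc1OCOC)=[Cr](=C=O)(=C=O)(=C=O)(=C=O)=C=O | intermediate
6 | pentacarbonyl[methoxy(2,5-bis(methoxymethoxy)phenyl)carbene]chromium | COC(c1cc(OCOC)ccc1OCOC)=[Cr](=C=O)(=C=O)(=C=O)(=C=O)=C=O | intermediate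
7 | 4-methylpent-3-enoic acid | CC(C)=CCC(=O)O | starting material
8 | 1-(4-methylpent-3-enoyl)imidazole | CC(C)=CCC(=O)n1ccnc1 | intermediate
9 | N-methoxy-N,4-dimethylpent-3-enamide | CC(C)=CCC(=O)N(C)OC | intermediate
10 | trimethylsilylacetylene | C#C[Si](C)(C)C | starting material
11 | lithium (trimethylsilyl)acetylide | [Li]C#C[Si](C)(C)C | intermediate
12 | lithium 3-[methoxy(methyl)amino]-6-methyl-1-(trimethylsilyl)hept-5-en-1-yn-3-olate | CC(C)=CCC(O[Li])(C#C[Si](C)(C)C)N(C)OC | intermediate
13 | 6-methyl-1-(trimethylsilyl)hept-5-en-1-yn-3-one | CC(C)=CCC(=O)C#C[Si](C)(C)C | intermediate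
14 | (S)-6-methyl-1-(trimethylsilyl)hept-5-en-1-yn-3-ol | CC(C)=CC[C@H](O)C#C[Si](C)(C)C | intermediate
15 | (S)-3-(tert-butyldimethylsilyloxy)-6-methyl-1-(trimethylsilyl)hept-5-en-1-yne | CC(C)=CC[C@H](O[Si](C)(C)C(C)(C)C)C#C[Si](C)(C)C | intermediate
16 | (S)-3-(tert-butyldimethylsilyloxy)-6-methylhept-5-en-1-yne | CC(C)=CC[C@H](O[Si](C)(C)C(C)(C)C)C#C | intermediate
17 | tricarbonylchromium complex of naphthol 18 (Cr(CO)3 on ring B) | CC(C)=CC[C@H](O[Si](C)(C)C(C)(C)C)c1cc(OC)c2c(OCOC)ccc(OCOC)c2c1O.O=C=[Cr](=C=O)=C=O | intermediate
18 | (S)-2-[1-(tert-butyldimethylsilyloxy)-4-methylpent-3-enyl]-4-methoxy-5,8-bis(methoxymethoxy)naphthalen-1-ol | CC(C)=CC[C@H](O[Si](C)(C)C(C)(C)C)c1cc(OC)c2c(OCOC)ccc(OCOC)c2c1O | intermediate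
19 | (S)-2-[1-(tert-butyldimethylsilyloxy)-4-methylpent-3-enyl]-5,8-bis(methoxymethoxy)naphthalene-1,4-dione | CC(C)=CC[C@H](O[Si](C)(C)C(C)(C)C)C1=CC(=O)c2c(OCOC)ccc(OCOC)c2C1=O | intermediate
20 | (S)-2-(1-hydroxy-4-methylpent-3-enyl)-5,8-bis(methoxymethoxy)naphthalene-1,4-dione | CC(C)=CC[C@H](O)C1=CC(=O)c2c(OCOC)ccc(OCOC)c2C1=O | intermediate
21 | (S)-1-[5,8-bis(methoxymethoxy)-1,4-dioxo-1,4-dihydronaphthalen-2-yl]-4-methylpent-3-enyl 3-methylbutanoate | CC(C)=CC[C@H](OC(=O)CC(C)C)C1=CC(=O)c2c(OCOC)ccc(OCOC)c2C1=O | intermediate
22 | isovalerylalkannin | CC(C)=CC[C@H](OC(=O)CC(C)C)C1=CC(=O)c2c(O)ccc(O)c2C1=O | target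

**Step count**

Total steps: 12. Longest linear sequence: 10 steps (steps 3 to 12, from 4-methylpent-3-enoic acid).

**Steps most likely to fail, with fallbacks**

Step 8. The vinylcarbene may cyclise without taking up CO, or the electron-rich naphthol may be degraded by air during demetalation, so that little of ring B is obtained. The fallback closes ring B by a carbanion cyclisation instead. It sets out from aryl bromide 2 and alkyne 16 and comes back to the route at quinone 19. Lithiation of 2 between bromine and the neighbouring MOM ether with LiN(i-Pr)2 (THF, −78 °C) and acylation with N-methoxy-N-methylacetamide should give 1-[2-bromo-3,6-bis(methoxymethoxy)phenyl]ethanone F1. Sonogashira coupling of F1 with 16 (PdCl2(PPh3)2, CuI, Et3N, 60 °C) should give (S)-1-[2-[3-(tert-butyldimethylsilyloxy)-6-methylhept-5-en-1-ynyl]-3,6-bis(methoxymethoxy)phenyl]ethanone F2. Treatment with KN(SiMe3)2 (toluene, −78 °C to rt, short time) should close ring B by 6-endo-dig attack of the methyl ketone enolate on the alkyne and give (S)-3-[1-(tert-butyldimethylsilyloxy)-4-methylpent-3-enyl]-5,8-bis(methoxymethoxy)naphthalen-1-ol F3. Oxidation of F3 at the free para position with PhI(OCOCF3)2 in MeCN/H2O at 0 °C should give 19; because ring A is symmetrically substituted, the 3-substituted quinone is the same compound as the 2-substituted one.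

Step 5. The trisubstituted alkene of 13 may migrate into conjugation with the ketone before or during reduction (a risk already present in step 4), and facial selectivity may be incomplete. The fallback avoids the β,γ-unsaturated ynone altogether. It sets out from trimethylsilylacetylene 10 and comes back at alcohol 14. Formylation of the lithium acetylide (n-BuLi, THF, −78 °C; DMF; aqueous KH2PO4 quench) should give 3-(trimethylsilyl)prop-2-ynal F4. Brown allylation with (−)-Ipc2B(allyl) (Et2O, −78 °C, ethanolamine work-up) should give (S)-1-(trimethylsilyl)hex-5-en-1-yn-3-ol F5, the chair transition state placing the alkynyl group equatorial. Cross-metathesis of F5 with 2-methylbut-2-ene, using the second-generation Grubbs catalyst RuCl2(=CHPh)(PCy3)(1,3-dimesitylimidazolidin-2-ylidene) at 40 °C, should turn the vinyl group into the 2-methylprop-1-enyl terminus and give 14.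

Step 12. Once the naphthazarin is unmasked, acid may ionise the benzylic C–O bond with loss of the acyloxy group, or may add across the trisubstituted alkene. The fallback reverses the order of deprotection and acylation. It sets out from alcohol 20 and comes back at target 22. Hydrolysis of the MOM ethers of 20 under the dilute HCl conditions of step 12 should give alkannin F6, whose benzylic hydroxyl is a poorer leaving group than an ester. Steglich acylation of F6 with 3-methylbutanoic acid (DCC, DMAP cat., CH2Cl2, 0 °C) should then be selective for the side-chain hydroxyl, because the two peri hydroxyls are held in hydrogen bonds to the quinone carbonyls, and give 22 without any acid treatment of the ester.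

**Further compounds**

F1 | step 8 | 1-[2-bromo-3,6-bis(methoxymethoxy)phenyl]ethanone | CC(=O)c1c(OCOC)ccc(OCOC)c1Br
F2 | step 8 | (S)-1-[2-[3-(tert-butyldimethylsilyloxy)-6-methylhept-5-en-1-ynyl]-3,6-bis(methoxymethoxy)phenyl]ethanone | CC(C)=CC[C@H](O[Si](C)(C)C(C)(C)C)C#Cc1c(OCOC)ccc(OCOC)c1C(C)=O
F3 | step 8 | (S)-3-[1-(tert-butyldimethylsilyloxy)-4-methylpent-3-enyl]-5,8-bis(methoxymethoxy)naphthalen-1-ol | CC(C)=CC[C@H](O[Si](C)(C)C(C)(C)C)c1cc(O)c2c(OCOC)ccc(OCOC)c2c1
F4 | step 5 | 3-(trimethylsilyl)prop-2-ynal | C[Si](C)(C)C#CC=O
F5 | step 5 | (S)-1-(trimethylsilyl)hex-5-en-1-yn-3-ol | C=CC[C@H](O)C#C[Si](C)(C)C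
F6 | step 12 | alkannin | CC(C)=CC[C@H](O)C1=CC(=O)c2c(O)ccc(O)c2C1=O
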